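**Next charge.** As I read the two earlier runs now, one decision is open: whether the next flask keeps its reagent below the substrate, or whether I top the reagent up to the substrate charge.

| setting | maple | birch | flask |
|---|---|---|---|
| substrate | 20 mM | 20 mM | 20 mM |
| reagent | 9.5 mM | 38 mM | 19.0 mM |
| remark | run made earlier | run made earlier |  |
| time |  |  | 4.0 d |

| run | time / d | target / % | side product A / % |
|---|---|---|---|
| maple | 0.417 | 17.5 | 8.5 |
| maple | 0.833 | 18.1 | 8.2 |
| maple | 1.25 | 17.9 | 9.8 |
| maple | 2.50 | 17.4 | 8.3 |
| maple | 5.00 | 17.5 | 8.9 |
| birch | 0.417 | 36.6 | 20.3 |
| birch | 0.833 | 36.4 | 19.9 |
| birch | 1.25 | 37.0 | 20.9 |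
| birch | 2.50 | 37.0 | 20.7 |
| birch | 5.00 | 36.6 | 20.2 |

(each reading ± 0.5 percentage points)

1. share of target in target plus side product A at 8.0 min
2. share of target in target plus side product A at 3.0 h
3. share of target in target plus side product A at 4.0 d
4. which of target and side product A there is more of at 4.0 d

- the numbers in the tables scatter by 0.5 percentage points (one standard deviation)
- steps thought possible: substrate <-> intermediate A; substrate -> intermediate B; reagent + intermediate B -> target; reagent + intermediate A -> side product A; reagent + intermediate B -> side product B

**Smaller charge.** Every listed product step takes one reagent. Target in maple reads 17.5 % at 0.417 d and 17.5 % at 5.00 d, flat within the scatter, and birch is flat too. Reckoned per unit of the smaller charge, maple gives 36.8 % of target per reagent charged and birch 36.6 % per substrate charged, so the two readings agree. The smaller charge, the limiting reagent, therefore sets the amount of target in these two runs.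

**The shortfall.** I define the shortfall as one minus reagent charge over substrate charge, the part of the substrate that finds no partner: 5.00 % for this flask. Substrate leaves irreversibly to intermediate B, which moves onward by steps that need reagent, so I expect the shortfall to stand as intermediate B.

**My decision.** I reckon target at 35.0 %. Birch, with 38 mM of reagent, reads 36.6 % of target at 5.00 d, which is 1.6 percentage points above my figure, and with a gap of that size I leave the charge as it is.

**The forecast.** It gives shares of 64.5 %, 65 % and 65.3 % at the three times, with target ahead, and says of the early share: “Early shares are unobserved: probably similar, but intermediate lag makes them uncertain.”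

**The flask.** The flask gives shares of 56.1 %, 69.7 % and 70.4 %, with target ahead at 36.8 %, against my 35.0 %, and side product A at 15.5 %.

    substrate ⇌ intermediate A (K = 0.537, k = 6.19 × 10⁻⁴ /s)
    substrate → intermediate B (k = 0.00189 /s)
    reagent + intermediate B → target (k = 0.0462 /M/s)
    reagent + intermediate A → side product A (k = 0.143 /M/s)
    reagent + intermediate B → side product B (k = 0.0536 /M/s)

At 0.00375 d the flask's substrate goes to intermediate B 3.1 times faster than to intermediate A, forward step alone. By 4.0 d the net turnover into intermediate B is 84.5 % of the substrate charged, beside 15.5 % of side product A. Intermediate B stands at 5.00 % in this flask, against a shortfall of 5.00 %. The neighbour with 7.6 mM of reagent has a shortfall of 62.0 % and holds 62.0 % of intermediate B.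

(The earlier runs and the new flask are simulated with made-up constants, noise included.)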